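Early on, at the first reading of 0.667 h, the birch run already stood level, far short of using up its Q, and that early stop is what I had to carry to the new flask.

| flask | Q | Z | remark | time |
|---|---|---|---|---|
| birch | 15 mM | 3.8 mM | run made earlier |  |
| oak | 15 mM | 15 mM | run made earlier |  |
| flask | 15 mM | 7.50 mM |  | 5.0 h |

- birch (time / h: E / %, Q / %): 0.667: 26, 76; 1.33: 25, 73; 2.00: 26, 75; 2.50: 24, 76; 3.00: 27, 76
- oak (time / h: E / %, Q / %): 0.667: 99, 2; 1.33: 102, 0; 2.00: 100, 1; 2.50: 102, 0; 3.00: 102, 1

(readings scatter by 1.5 percentage points)

- the earlier runs were read with a standard deviation of 1.5 percentage points
- the reaction counts as stopped when no species that holds the Q changes by six tenths of a point or more over the second half of the time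

1. the state of affairs at 5.0 h: stopped, and by what, or still going (it is still moving / all of Q has reacted / Z has run out first)
2. how much E there is at 5.0 h, in percent of the Q charged
3. amount of E if the flask were left three thousand times as long, in percent of the Q charged

From 0.667 h on, the birch and oak readings stood level and showed no rate to read, so I divided the amount of E made by the amount of Q lost, a ratio in which time does not appear. Averaged over the birch readings, E stood at 25.6 % of the Q charged, and Q had lost 24.8 %, so one Q went into about one E. The birch charge of Z was 25.3 % of the Q charge. If Z had run out there, E divided by that fraction gave the yield per Z, the E made for each Z used: 1.01. Z was then the limiting reagent of birch, and the flask, charged with 50.0 %, had a ceiling of 50.5 %. The flask's Z was twice that of birch and half that of oak, and both runs were level by 0.667 h, so I expected the flask to be stopped well before 5.0 h.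

The weak link was that "if", since a balance could also have stopped birch. Oak mended it: it reached 101 % E, more than birch, with Q near 0.800 %, and it gave 1.01 E per Z.

The forecast, slightly below my ceiling, held that “The birch plateau therefore means Z is exhausted”. It gave Z has run out first, with 50 % E (48.5 % to 51.5 %) and 50 % for the long wait (48 % to 53 %).

The flask gave Z has run out first, with 50.0 % E at 5.00 h and 50.0 % for the long wait.

    Q + Z → E, rate k1*[Q]^0.5*[Z]^0.5 (k = 0.00381 s⁻¹)

The conversion of Q and Z into E ran while Z lasted, with half of its turnover done by 1.95 min, and by 0.500 h the flask held Z at 0 %, having made 1.00 E per Z charged. From then on the flask stood at Q 50.0 % and E 50.0 %, unchanged to 50.0 h. A neighbour flask charged with 0.127 equiv of Z has a ceiling, by the yield per Z, of 12.8 %, and it ended with 12.7 % E.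

The numbers in the tables were generated by integration for substances that don't exist.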